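**Retrosynthetic overview**
1. Target 13 ⇒ the allylic C6–O ester bond is made last, from the C6-epimeric diol 10 and 4-acetoxybenzoic acid 11 through a common C6–C7–C8 allyl cation; this step fixes C6.
2. 10 ⇒ C4–isopropyl bond: bicyclic β-hydroxy ketone 9 + iPrMgCl (fixes C4).
3. 9 ⇒ C7=C8 by ring-closing metathesis of cyclopentanone 8 (the seven-membered ring is formed second, onto the five-membered ring).
4. 8 ⇒ C1–CH3 and C5–C6 bonds: asymmetric conjugate addition of Me3Al to enone 5, then aldol with acrolein 6 (fixes C1 and C5).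
5. 5 ⇒ 3-ethoxycyclopent-2-en-1-one 1 (five-membered ring bought) + 4-bromo-2-methylbut-1-ene 2.

Assumption: C1–C15 in the text are daucane locants (C1 = ring-fusion carbon bearing the C15 methyl, C4 = isopropyl carbinol, C5 = ring-fusion CH, C6 = ester carbon, C7=C8 = ring alkene bearing the C14 methyl; β = the face of the C15 methyl), systematic names use azulene locants, and 8, 9 and 10 are carried as mixtures of C6 epimers (6S major), so their SMILES leave C6 undefined.

**Step 1**
Reactants: 1 3-ethoxycyclopent-2-en-1-one; 2 4-bromo-2-methylbut-1-ene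
Product: 5 3-(3-methylbut-3-en-1-yl)cyclopent-2-en-1-one, via Grignard reagent 3 (not isolated), via magnesium alkoxide adduct 4 (not isolated)
Conditions: 2, Mg, THF, rt; then 1, 0 °C → rt; then 1 M HCl, 0 °C
Reagents that add atoms: water, O
Why: Stork–Danheiser transposition: the Grignard reagent adds 1,2 to the carbonyl of the vinylogous ester and aqueous acid then expels water and ethanol to give the β-alkyl enone; no stereocentre is formed.

**Step 2**
Reactants: 5 3-(3-methylbut-3-en-1-yl)cyclopent-2-en-1-one; 6 acrolein (prop-2-enal)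
Product: 8 (2S,3S)-2-(1-hydroxyprop-2-en-1-yl)-3-methyl-3-(3-methylbut-3-en-1-yl)cyclopentan-1-one (carbinol epimers), via aluminium enolate 7 (not isolated)
Conditions: Me3Al (2 equiv), Cu(OTf)2 (5 mol %), [Ag(NHC*)]2 (2.5 mol %; NHC* = chiral sulfonate-bearing imidazolin-2-ylidene), THF, −78 °C; then acrolein (4 equiv), −78 °C; aq. Rochelle salt
Reagents that add atoms: trimethylaluminium, C[Al](C)C
Why: Copper–NHC-catalysed asymmetric conjugate addition of Me3Al to the β-substituted cyclopentenone sets the C1 quaternary centre (the ligand enantiomer used is the one that gives 1S), and the aluminium enolate 7 then adds to acrolein in a closed Zimmerman–Traxler aldol on the C5 face anti to the longer C1 chain (C6 cis to the new methyl, expected about 3:1, minor C5 epimer removed after step 3), the E-enolate favouring the anti 6S carbinol while C6 is deliberately left uncontrolled.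

**Step 3**
Reactants: 8 (2S,3S)-2-(1-hydroxyprop-2-en-1-yl)-3-methyl-3-(3-methylbut-3-en-1-yl)cyclopentan-1-one (carbinol epimers)
Product: 9 (3aS,8aS)-8-hydroxy-3a,6-dimethyl-3,3a,4,5,8,8a-hexahydroazulen-1(2H)-one (carbinol epimers; trans-fused)
Conditions: second-generation Hoveyda–Grubbs catalyst (5 mol %), 1,4-benzoquinone (10 mol %), toluene (0.005 M), 80 °C
Reagents that add atoms: none
Why: Ring-closing metathesis of the vinyl carbinol onto the 1,1-disubstituted alkene closes the seven-membered ring as the trisubstituted C7=C8 alkene with loss of ethene (benzoquinone stops Ru–H isomerisation of the allylic alcohol); no stereocentre is touched, the trans C5/C1 relationship of 8 becomes the trans ring fusion, and the minor cis-fused isomers are separated here.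

**Step 4**
Reactants: 9 (3aS,8aS)-8-hydroxy-3a,6-dimethyl-3,3a,4,5,8,8a-hexahydroazulen-1(2H)-one (carbinol epimers)
Product: 10 (3R,3aS,8aS)-6,8a-dimethyl-3-(propan-2-yl)-1,2,3,3a,4,7,8,8a-octahydroazulene-3,4-diol (epimers at the secondary carbinol)
Conditions: iPrMgCl (4 equiv), LaCl3·2LiCl (1.2 equiv), THF, −20 → 0 °C; aq. NH4Cl
Reagents that add atoms: isopropylmagnesium chloride, CC(C)[Mg]Cl
Why: Lanthanide-promoted Grignard 1,2-addition (LaCl3·2LiCl suppresses enolisation, reduction and retro-aldol, so C5 is not scrambled): the isopropyl group enters the C4 carbonyl from the α face, anti to the adjacent C5–C6 bond and to the C15 methyl, giving the 4β (4R) tertiary alcohol.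

**Step 5**
Reactants: 10 (3R,3aS,8aS)-6,8a-dimethyl-3-(propan-2-yl)-1,2,3,3a,4,7,8,8a-octahydroazulene-3,4-diol (epimers at the secondary carbinol); 11 4-acetoxybenzoic acid
Product: 13 (3R,3aS,4S,8aS)-3-hydroxy-6,8a-dimethyl-3-(propan-2-yl)-1,2,3,3a,4,7,8,8a-octahydroazulen-4-yl 4-hydroxybenzoate (target), via acetate-protected ester 12 (not isolated)
Conditions: Re2O7 (3 mol %), 11 (3 equiv), 4 Å MS, CH2Cl2/MeCN 4:1, 0 °C → rt; then pyrrolidine (8 equiv), MeOH, 0 °C → rt
Reagents that add atoms: none
Why: Proposed new method: a Re2O7-catalysed stereoconvergent dehydrative allylic acyloxylation, in which both C6 epimers of 10 condense with perrhenate and ionise to the same C6–C7–C8 allyl cation/perrhenate ion pair (the tertiary C8 terminus makes this far easier than ionisation of the non-allylic C4–OH, which also cannot close onto the cation), acid 11 captures the cation at the secondary terminus C6 from the α face because the β trajectory is syn-axial to the C15 methyl and the 4β-OH, and, since allylic esters of this kind re-ionise under perrhenic acid, the equatorial 6α (6S) ester with the trisubstituted C7=C8 alkene is also the expected thermodynamic product, so the C6–O bond and the C6 configuration are set here whatever the epimer ratio of 10; the closest known reaction type is the Re2O7- or Ph3SiOReO3-catalysed 1,3-transposition and dehydrative substitution of allylic alcohols by O and N nucleophiles under thermodynamic control (not shown for carboxylic acids or for stereoconvergent ester formation); the phenolic acetate is then cleaved in the same flask by aminolysis with pyrrolidine, which leaves the hindered secondary benzoate intact.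

**Compound list**
1 | 3-ethoxycyclopent-2-en-1-one | CCOC1=CC(=O)CC1 | starting material
2 | 4-bromo-2-methylbut-1-ene | CC(=C)CCBr | starting material
3 | (3-methylbut-3-en-1-yl)magnesium bromide | CC(=C)CC[Mg]Br | intermediate
4 | bromomagnesium 3-ethoxy-1-(3-methylbut-3-en-1-yl)cyclopent-2-en-1-olate (racemic) | CCOC1=CC(CCC(C)=C)(O[Mg]Br)CC1 | intermediate
5 | 3-(3-methylbut-3-en-1-yl)cyclopent-2-en-1-one | O=C1C=C(CCC(C)=C)CC1 | intermediate
6 | acrolein (prop-2-enal) | C=CC=O | starting material
7 | dimethylaluminium (3S)-3-methyl-3-(3-methylbut-3-en-1-yl)cyclopent-1-en-1-olate | C[Al](C)OC1=C[C@@](C)(CCC(C)=C)CC1 | intermediate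
8 | (2S,3S)-2-(1-hydroxyprop-2-en-1-yl)-3-methyl-3-(3-methylbut-3-en-1-yl)cyclopentan-1-one, carbinol (C6) epimers, 6S major | C=CC(O)[C@@H]1[C@@](C)(CCC(C)=C)CCC1=O | intermediate
9 | (3aS,8aS)-8-hydroxy-3a,6-dimethyl-3,3a,4,5,8,8a-hexahydroazulen-1(2H)-one, trans-fused, carbinol (C6) epimers | CC1=CC(O)[C@@H]2[C@@](C)(CC1)CCC2=O | intermediate
10 | (3R,3aS,8aS)-6,8a-dimethyl-3-(propan-2-yl)-1,2,3,3a,4,7,8,8a-octahydroazulene-3,4-diol, 4β-OH, trans-fused, secondary carbinol (C6) epimers | CC1=CC(O)[C@@H]2[C@@](C)(CC1)CC[C@@]2(O)C(C)C | intermediate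
11 | 4-acetoxybenzoic acid | CC(=O)Oc1ccc(cc1)C(O)=O | starting material
12 | (3R,3aS,4S,8aS)-3-hydroxy-6,8a-dimethyl-3-(propan-2-yl)-1,2,3,3a,4,7,8,8a-octahydroazulen-4-yl 4-(acetyloxy)benzoate | CC1=C[C@H](OC(=O)c2ccc(OC(C)=O)cc2)[C@@H]2[C@@](C)(CC1)CC[C@@]2(O)C(C)C | intermediate
13 | (3R,3aS,4S,8aS)-3-hydroxy-6,8a-dimethyl-3-(propan-2-yl)-1,2,3,3a,4,7,8,8a-octahydroazulen-4-yl 4-hydroxybenzoate | CC1=C[C@H](OC(=O)c2ccc(O)cc2)[C@@H]2[C@@](C)(CC1)CC[C@@]2(O)C(C)C | target

**Step count and risks**
Total steps: 5. Longest linear sequence: 5 (from 1 or 2 to 13).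

Most likely to fail, first: step 5, the new acyloxylation. The cation may lose a proton to give dienes, the facial or thermodynamic preference at C6 may be weaker than argued, or the tertiary C4–OH may not survive perrhenic acid. The fallback uses only known chemistry and sets out from 10. MnO2 in CH2Cl2 oxidises only the allylic carbinol and merges both epimers into (3R,3aR,8aS)-3-hydroxy-6,8a-dimethyl-3-(propan-2-yl)-2,3,3a,7,8,8a-hexahydroazulen-4(1H)-one F1. Hydroxyl-directed reduction with Me4NBH(OAc)3 (MeCN/AcOH, −30 °C) delivers hydride from boron bound to the 4β-oxygen onto the β face of C6 and gives the anti-1,3-diol (3R,3aS,4S,8aS)-6,8a-dimethyl-3-(propan-2-yl)-1,2,3,3a,4,7,8,8a-octahydroazulene-3,4-diol F2. Steglich esterification of F2 with 11 (DIC, DMAP, CH2Cl2) acylates only the secondary alcohol and comes back to the route at 12, which pyrrolidine converts to 13 as in step 5.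

Second: step 2. The enantioselectivity with this functionalised cyclopentenone, the aldol of an aluminium enolate with acrolein in the presence of residual Me3Al, and the modest C5 facial ratio are all uncertain. The fallback sets out from 2 (as Grignard reagent 3) and forms the other C1–C bond in the asymmetric step. Copper-catalysed asymmetric conjugate addition of 3 to bought 3-methylcyclopent-2-en-1-one F3 (Cu(OTf)2, chiral imidazolinium salt as NHC precursor, Et2O, 0 °C), run with Me3SiCl/Et3N trapping, gives trimethyl{[(3S)-3-methyl-3-(3-methylbut-3-en-1-yl)cyclopent-1-en-1-yl]oxy}silane F4. An open-transition-state Mukaiyama aldol of F4 with acrolein 6 (BF3·OEt2, CH2Cl2, −78 °C) comes back to the route at 8 and gives a separate handle (Lewis acid size) on the C5 ratio.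

Third: step 4. iPrMgCl may act as a base or hydride donor toward the hindered β-alkoxy ketone, or trigger retro-aldol. The fallback sets out from 9. The less basic isopropenylmagnesium bromide with CeCl3 (THF, −78 °C) adds from the same α face to give (3S,3aS,8aS)-6,8a-dimethyl-3-(prop-1-en-2-yl)-1,2,3,3a,4,7,8,8a-octahydroazulene-3,4-diol F5. Hydrogenation with H2 and RhCl(PPh3)3 (benzene, rt) reduces only the 1,1-disubstituted alkene and comes back to the route at 10.

**Further compounds**
F1 | step 5 | (3R,3aR,8aS)-3-hydroxy-6,8a-dimethyl-3-(propan-2-yl)-2,3,3a,7,8,8a-hexahydroazulen-4(1H)-one | CC1=CC(=O)[C@@H]2[C@@](C)(CC1)CC[C@@]2(O)C(C)C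
F2 | step 5 | (3R,3aS,4S,8aS)-6,8a-dimethyl-3-(propan-2-yl)-1,2,3,3a,4,7,8,8a-octahydroazulene-3,4-diol | CC1=C[C@H](O)[C@@H]2[C@@](C)(CC1)CC[C@@]2(O)C(C)C
F3 | step 2 | 3-methylcyclopent-2-en-1-one (bought) | CC1=CC(=O)CC1
F4 | step 2 | trimethyl{[(3S)-3-methyl-3-(3-methylbut-3-en-1-yl)cyclopent-1-en-1-yl]oxy}silane | C[Si](C)(C)OC1=C[C@@](C)(CCC(C)=C)CC1
F5 | step 4 | (3S,3aS,8aS)-6,8a-dimethyl-3-(prop-1-en-2-yl)-1,2,3,3a,4,7,8,8a-octahydroazulene-3,4-diol (secondary carbinol epimers) | CC1=CC(O)[C@@H]2[C@@](C)(CC1)CC[C@@]2(O)C(C)=C
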